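Everything rests on assembling ring A of the flavone half instead of functionalising it. That ring is a phloroglucinol whose oxygens at C5, C7 and C8a need three different labels and whose C8 holds ring B of the flavanone half, wedged between two of them. One thermal Danheiser benzannulation joins 3-benzyloxycyclobutenone to the triisopropylsilyl ynol ether of 2-benzyloxy-5-bromophenylacetylene. It forms C8–C8a and C6–C7, closes the benzene ring and leaves C8a–OH free, C7–OTIPS and C5–OBn. The crowded C8–C3' bond is inherited from the aryl–alkyne bond. The spectator bromide later becomes the boronic acid for an enantioselective conjugate addition that sets flavanone C2 as (S).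

Key step: step 6

Remark on labels: C2–C8a denote the flavone (apigenin) half, C1'–C6' denote ring B, and "flavanone C2" is the only stereocentre.
Remark on the axis: the C8–C3' bond has three ortho substituents and the target carries no axial descriptor, so free rotation is assumed and no axial stereochemistry is drawn.
Remark on step 14: the facial sense of the ligand is extrapolated from cyclic enones, where the (S)-ligand leads to (R)-3-aryl-3-methylcyclohexanones. Attack on the same face of a chromone corresponds to (R) at C2, so the (R)-ligand is specified.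

Step 1
Reactants: 1 ethoxyacetylene; 2 acetone
Product: 4 3-ethoxycyclobut-2-en-1-one, via ketene 3 (not isolated)
Conditions: acetone vapour over a glowing filament (ketene generator); gas stream into 1 (hexanes solution), CH2Cl2, 0 °C
Reagents that add atoms: none
Why: The ketene–alkoxyalkyne [2+2] cycloaddition is polarity-matched, because the nucleophilic terminal alkyne carbon attacks the central ketene carbon, so the 3-alkoxycyclobutenone forms directly and without a stereocentre.

Step 2
Reactants: 4 3-ethoxycyclobut-2-en-1-one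
Product: 5 3-(benzyloxy)cyclobut-2-en-1-one
Conditions: BnOH (1.5 equiv), camphorsulfonic acid (5 mol%), toluene, 35 °C, reduced pressure (EtOH stripped off)
Reagents that add atoms: benzyl alcohol, OCc1ccccc1
Why: This acid-catalysed vinylogous transesterification (addition–elimination at C3 through the oxygen-stabilised hydroxycyclobutenyl cation) is pulled forward by removal of the volatile ethanol and runs well below the temperature of ring opening.

Step 3
Reactants: 6 4-bromo-2-iodophenol
Product: 7 1-(benzyloxy)-4-bromo-2-iodobenzene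
Conditions: BnBr, K2CO3, DMF, rt
Reagents that add atoms: benzyl bromide, BrCc1ccccc1
Why: Williamson etherification of an acidic halophenol leaves both aryl halides untouched.

Step 4
Reactants: 7 1-(benzyloxy)-4-bromo-2-iodobenzene
Product: 9 1-(benzyloxy)-4-bromo-2-ethynylbenzene, via trimethylsilylalkyne 8 (not isolated)
Conditions: Me3SiC≡CH, PdCl2(PPh3)2 (2 mol%), CuI (4 mol%), Et3N, THF, rt; silica plug, concentrate; K2CO3 (0.2 equiv), MeOH–THF, rt
Reagents that add atoms: trimethylsilylacetylene, C#C[Si](C)(C)C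
Why: Sonogashira coupling at room temperature selects the iodide over the bromide through its much faster oxidative addition to zerovalent palladium, and catalytic carbonate in methanol then protodesilylates the alkyne.

Step 5
Reactants: 9 1-(benzyloxy)-4-bromo-2-ethynylbenzene
Product: 12 {[2-(benzyloxy)-5-bromophenyl]ethynyloxy}triisopropylsilane, via lithium acetylide 10 (not isolated), via lithium ynolate 11 (not isolated)
Conditions: LiN(SiMe3)2, THF, −78 °C; t-BuOOLi (from anhydrous t-BuOOH and LiN(SiMe3)2, THF, −78 °C), −78 to 0 °C; i-Pr3SiOTf, −78 to 0 °C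
Reagents that add atoms: tert-butyl hydroperoxide, CC(C)(C)OO; triisopropylsilyl trifluoromethanesulfonate, CC(C)[Si](C(C)C)(C(C)C)OS(=O)(=O)C(F)(F)F
Why: Electrophilic oxygenation of the lithium acetylide by lithium tert-butyl peroxide gives the ynolate, the bulky silyl triflate traps it on oxygen, and an amide base in place of an alkyllithium spares the aryl bromide.

Step 6
Reactants: 5 3-(benzyloxy)cyclobut-2-en-1-one; 12 {[2-(benzyloxy)-5-bromophenyl]ethynyloxy}triisopropylsilane
Product: 17 5-(benzyloxy)-2-[2-(benzyloxy)-5-bromophenyl]-3-(triisopropylsilyloxy)phenol, via vinylketene 13 (not isolated), via vinylcyclobutenone 14 (not isolated), via dienylketene 15 (not isolated), via cyclohexadienone 16 (not isolated)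
Conditions: 12 (1.2 equiv), toluene, argon, 80 °C, slow addition of 5; then 110 °C
Reagents that add atoms: none
Why: This is a Danheiser benzannulation, closest in type to the established union of cyclobutenones with trialkylsilyloxyalkynes that leads to resorcinol monosilyl ethers. On heating, 5 undergoes conrotatory electrocyclic cleavage of its C1–C4 bond to vinylketene 13, which 12 intercepts in a ketene–alkyne [2+2] cycloaddition to vinylcyclobutenone 14, and 14 in turn ring-opens to dienylketene 15. Ring A is closed by disrotatory 6π electrocyclisation of 15, which links the terminal methylene carbon (C4a) to the ketene carbon (C8a) and gives cyclohexadienone 16, and enolisation to 17 makes the sequence irreversible. No stereocentre survives, since the one at C4 of 14 is erased when that ring opens. What must be controlled is orientation, and polarity does it: the ynol ether carbon that bears ring B is the nucleophilic terminus (future C8) and attacks the central ketene carbon (future C8a), so the aryl group is flanked by OH on one side and OTIPS on the other. The bulky silyl group holds back oxygen-to-carbon silyl migration, and slow addition of 5 to an excess of 12 keeps acylation of 17 by 13 low.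

Step 7
Reactants: 17 5-(benzyloxy)-2-[2-(benzyloxy)-5-bromophenyl]-3-(triisopropylsilyloxy)phenol
Product: 19 6-(benzyloxy)-3-[2-(benzyloxy)-5-bromophenyl]-2-hydroxy-4-(triisopropylsilyloxy)benzaldehyde, via salicyl alcohol 18 (not isolated)
Conditions: anhydrous MgCl2, Et3N, (CH2O)n, MeCN, 80 °C; then 1 M HCl
Reagents that add atoms: paraformaldehyde (reacts as formaldehyde), C=O
Why: In the Casnati–Skattebøl ortho-formylation the magnesium phenoxide delivers formaldehyde through a chelate only to the carbon next to the free hydroxyl (C4a, the sole open ortho site), a second formaldehyde oxidises salicyl alcohol 18 by hydride transfer, and no Lewis acid strong enough to harm benzyl ether, silyl ether or bromide is present.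

Step 8
Reactants: 19 6-(benzyloxy)-3-[2-(benzyloxy)-5-bromophenyl]-2-hydroxy-4-(triisopropylsilyloxy)benzaldehyde; 20 1-(benzyloxy)-4-ethynylbenzene
Product: 22 rac-1-{6-(benzyloxy)-3-[2-(benzyloxy)-5-bromophenyl]-2-hydroxy-4-(triisopropylsilyloxy)phenyl}-3-[4-(benzyloxy)phenyl]prop-2-yn-1-ol, via lithium acetylide 21 (not isolated)
Conditions: 20 (2.3 equiv), n-BuLi (2.2 equiv), THF, −78 °C; then 19, −78 to 0 °C; aq NH4Cl; crude product used at once
Reagents that add atoms: none
Why: This is a 1,2-addition of a lithium acetylide to an aldehyde in which the first equivalent deprotonates the phenol, all n-BuLi is consumed before 19 enters so that no bromine–lithium exchange can occur, and the carbinol stereocentre forms as a racemate that step 9 erases.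

Step 9
Reactants: 22 rac-1-{6-(benzyloxy)-3-[2-(benzyloxy)-5-bromophenyl]-2-hydroxy-4-(triisopropylsilyloxy)phenyl}-3-[4-(benzyloxy)phenyl]prop-2-yn-1-ol
Product: 25 5-(benzyloxy)-8-[2-(benzyloxy)-5-bromophenyl]-2-[4-(benzyloxy)phenyl]-7-(triisopropylsilyloxy)-4H-chromen-4-one, via ynone 23 (not isolated), via enaminone 24 (not isolated)
Conditions: activated MnO2, CH2Cl2, rt; filter, concentrate; Et2NH, EtOH–THF, 60 °C
Reagents that add atoms: none
Why: MnO2 oxidation of the benzylic propargylic alcohol gives the hydrogen-bonded ynone, and aza-Michael addition of the secondary amine followed by addition–elimination by the C8a phenol enforces 6-endo closure to the flavone instead of 5-exo closure to an aurone.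

Step 10
Reactants: 25 5-(benzyloxy)-8-[2-(benzyloxy)-5-bromophenyl]-2-[4-(benzyloxy)phenyl]-7-(triisopropylsilyloxy)-4H-chromen-4-one
Product: 27 5,7-bis(benzyloxy)-8-[2-(benzyloxy)-5-bromophenyl]-2-[4-(benzyloxy)phenyl]-4H-chromen-4-one, via caesium phenolate 26 (not isolated)
Conditions: CsF, BnBr, DMF, rt
Reagents that add atoms: benzyl bromide, BrCc1ccccc1
Why: Fluoride cleavage of the aryl silyl ether with in situ Williamson benzylation is done before any stereocentre exists so that the end game needs one neutral deprotection only, and any silyl loss during step 9 would feed into the same phenolate 26.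

Step 11
Reactants: 27 5,7-bis(benzyloxy)-8-[2-(benzyloxy)-5-bromophenyl]-2-[4-(benzyloxy)phenyl]-4H-chromen-4-one
Product: 28 (4-(benzyloxy)-3-{5,7-bis(benzyloxy)-2-[4-(benzyloxy)phenyl]-4-oxo-4H-chromen-8-yl}phenyl)boronic acid
Conditions: B2(OH)4, PdCl(XPhos)(2'-amino-1,1'-biphenyl-2-yl) (second-generation aminobiphenyl palladacycle, 2 mol%), XPhos (4 mol%), KOAc, EtOH–THF, 75 °C
Reagents that add atoms: tetrahydroxydiboron, OB(O)B(O)O
Why: Miyaura-type palladium-catalysed borylation of the unhindered aryl bromide with tetrahydroxydiboron gives the free boronic acid in one operation and tolerates the pyranone carbonyl, which a halogen–metal exchange would not.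

Step 12
Reactants: 29 1-(2,6-dihydroxy-4-methoxyphenyl)ethan-1-one
Product: 30 1-[2-(benzyloxy)-6-hydroxy-4-methoxyphenyl]ethan-1-one
Conditions: BnBr (1.05 equiv), K2CO3, acetone, reflux
Reagents that add atoms: benzyl bromide, BrCc1ccccc1
Why: Williamson etherification stops after one of the two equivalent hydroxyls, because the remaining one is locked in a strong hydrogen bond to the acetyl oxygen.

Step 13
Reactants: 30 1-[2-(benzyloxy)-6-hydroxy-4-methoxyphenyl]ethan-1-one
Product: 32 5-(benzyloxy)-7-methoxy-4H-chromen-4-one, via enaminone 31 (not isolated)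
Conditions: Me2NCH(OMe)2, toluene, 95 °C; concentrate; 2 M aq HCl, CH2Cl2, rt
Reagents that add atoms: N,N-dimethylformamide dimethyl acetal, COC(OC)N(C)C
Why: In the enaminone chromone synthesis the methyl ketone condenses with the amide acetal, and acid then promotes addition–elimination by the ortho phenol to close the 2,3-unsubstituted pyranone.

Step 14
Reactants: 28 (4-(benzyloxy)-3-{5,7-bis(benzyloxy)-2-[4-(benzyloxy)phenyl]-4-oxo-4H-chromen-8-yl}phenyl)boronic acid; 32 5-(benzyloxy)-7-methoxy-4H-chromen-4-one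
Product: 33 (2S)-5-(benzyloxy)-2-(4-(benzyloxy)-3-{5,7-bis(benzyloxy)-2-[4-(benzyloxy)phenyl]-4-oxo-4H-chromen-8-yl}phenyl)-7-methoxy-2,3-dihydro-4H-chromen-4-one
Conditions: 32 (1.5 equiv), Pd(OCOCF3)2 (10 mol%), (R)-4-tert-butyl-2-(pyridin-2-yl)-4,5-dihydrooxazole (12 mol%), NH4PF6 (30 mol%), H2O (5 equiv), ClCH2CH2Cl, 60 °C
Reagents that add atoms: none
Why: In this asymmetric palladium-catalysed conjugate addition of an arylboronic acid to a chromone, transmetalation to the cationic divalent palladium–pyridinooxazoline complex is followed by enantiodetermining migratory insertion of C2=C3 and protonolysis of the palladium enolate, the tert-butyl group of the (R)-ligand steers ring B to the face of C2 that gives (S), the base-free medium avoids retro-oxa-Michael racemisation, and the 2-aryl-substituted flavone enone of 28 is too hindered and electron-rich to compete.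

Step 15
Reactants: 33 (2S)-5-(benzyloxy)-2-(4-(benzyloxy)-3-{5,7-bis(benzyloxy)-2-[4-(benzyloxy)phenyl]-4-oxo-4H-chromen-8-yl}phenyl)-7-methoxy-2,3-dihydro-4H-chromen-4-one
Product: 34 (2S)-2-{3-[5,7-dihydroxy-2-(4-hydroxyphenyl)-4-oxo-4H-chromen-8-yl]-4-hydroxyphenyl}-5-hydroxy-7-methoxy-2,3-dihydro-4H-chromen-4-one
Conditions: H2 (1 atm), Pd/C (10 wt%), THF–MeOH, rt, stopped at full debenzylation
Reagents that add atoms: none
Why: Catalytic hydrogenolysis removes all five benzyl ethers under neutral conditions, in which the aryl methyl ether, the flavone C2=C3 bond and the base-sensitive flavanone C2 stereocentre are expected to persist.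

Compound list
1 | ethoxyacetylene | C#COCC | starting material
2 | acetone | CC(C)=O | starting material
3 | ketene | C=C=O | intermediate
4 | 3-ethoxycyclobut-2-en-1-one | CCOC1=CC(=O)C1 | intermediate
5 | 3-(benzyloxy)cyclobut-2-en-1-one | O=C1C=C(OCc2ccccc2)C1 | intermediate
6 | 4-bromo-2-iodophenol | Oc1ccc(Br)cc1I | starting material
7 | 1-(benzyloxy)-4-bromo-2-iodobenzene | Brc1ccc(OCc2ccccc2)c(I)c1 | intermediate
8 | {[2-(benzyloxy)-5-bromophenyl]ethynyl}trimethylsilane | C[Si](C)(C)C#Cc1cc(Br)ccc1OCc1ccccc1 | intermediate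
9 | 1-(benzyloxy)-4-bromo-2-ethynylbenzene | C#Cc1cc(Br)ccc1OCc1ccccc1 | intermediate
10 | lithium [2-(benzyloxy)-5-bromophenyl]acetylide | [Li+].[C-]#Cc1cc(Br)ccc1OCc1ccccc1 | intermediate
11 | lithium 2-[2-(benzyloxy)-5-bromophenyl]ethynolate | [Li+].[O-]C#Cc1cc(Br)ccc1OCc1ccccc1 | intermediate
12 | {[2-(benzyloxy)-5-bromophenyl]ethynyloxy}triisopropylsilane | CC(C)[Si](OC#Cc1cc(Br)ccc1OCc1ccccc1)(C(C)C)C(C)C | intermediate
13 | 3-(benzyloxy)buta-1,3-dien-1-one (vinylketene) | C=C(OCc1ccccc1)C=C=O | intermediate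
14 | rac-2-[2-(benzyloxy)-5-bromophenyl]-4-[1-(benzyloxy)vinyl]-3-(triisopropylsilyloxy)cyclobut-2-en-1-one | O=C1C(c2cc(Br)ccc2OCc2ccccc2)=C(O[Si](C(C)C)(C(C)C)C(C)C)C1C(=C)OCc1ccccc1 | intermediate
15 | 5-(benzyloxy)-2-[2-(benzyloxy)-5-bromophenyl]-3-(triisopropylsilyloxy)hexa-1,3,5-trien-1-one (ketene and vinyl ether termini cis on the central double bond) | O=C=C(c1cc(Br)ccc1OCc1ccccc1)/C(O[Si](C(C)C)(C(C)C)C(C)C)=C\C(=C)OCc1ccccc1 | intermediate
16 | 5-(benzyloxy)-2-[2-(benzyloxy)-5-bromophenyl]-3-(triisopropylsilyloxy)cyclohexa-2,4-dien-1-one | O=C1CC(OCc2ccccc2)=CC(O[Si](C(C)C)(C(C)C)C(C)C)=C1c1cc(Br)ccc1OCc1ccccc1 | intermediate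
17 | 5-(benzyloxy)-2-[2-(benzyloxy)-5-bromophenyl]-3-(triisopropylsilyloxy)phenol | Oc1cc(OCc2ccccc2)cc(O[Si](C(C)C)(C(C)C)C(C)C)c1-c1cc(Br)ccc1OCc1ccccc1 | intermediate
18 | 3-(benzyloxy)-6-[2-(benzyloxy)-5-bromophenyl]-2-(hydroxymethyl)-5-(triisopropylsilyloxy)phenol | OCc1c(O)c(-c2cc(Br)ccc2OCc2ccccc2)c(O[Si](C(C)C)(C(C)C)C(C)C)cc1OCc1ccccc1 | intermediate
19 | 6-(benzyloxy)-3-[2-(benzyloxy)-5-bromophenyl]-2-hydroxy-4-(triisopropylsilyloxy)benzaldehyde | O=Cc1c(O)c(-c2cc(Br)ccc2OCc2ccccc2)c(O[Si](C(C)C)(C(C)C)C(C)C)cc1OCc1ccccc1 | intermediate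
20 | 1-(benzyloxy)-4-ethynylbenzene | C#Cc1ccc(OCc2ccccc2)cc1 | starting material
21 | lithium [4-(benzyloxy)phenyl]acetylide | [Li+].[C-]#Cc1ccc(OCc2ccccc2)cc1 | intermediate
22 | rac-1-{6-(benzyloxy)-3-[2-(benzyloxy)-5-bromophenyl]-2-hydroxy-4-(triisopropylsilyloxy)phenyl}-3-[4-(benzyloxy)phenyl]prop-2-yn-1-ol | OC(C#Cc1ccc(OCc2ccccc2)cc1)c1c(O)c(-c2cc(Br)ccc2OCc2ccccc2)c(O[Si](C(C)C)(C(C)C)C(C)C)cc1OCc1ccccc1 | intermediate
23 | 1-{6-(benzyloxy)-3-[2-(benzyloxy)-5-bromophenyl]-2-hydroxy-4-(triisopropylsilyloxy)phenyl}-3-[4-(benzyloxy)phenyl]prop-2-yn-1-one | O=C(C#Cc1ccc(OCc2ccccc2)cc1)c1c(O)c(-c2cc(Br)ccc2OCc2ccccc2)c(O[Si](C(C)C)(C(C)C)C(C)C)cc1OCc1ccccc1 | intermediate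
24 | 1-{6-(benzyloxy)-3-[2-(benzyloxy)-5-bromophenyl]-2-hydroxy-4-(triisopropylsilyloxy)phenyl}-3-[4-(benzyloxy)phenyl]-3-(diethylamino)prop-2-en-1-one | CCN(CC)C(=CC(=O)c1c(O)c(-c2cc(Br)ccc2OCc2ccccc2)c(O[Si](C(C)C)(C(C)C)C(C)C)cc1OCc1ccccc1)c1ccc(OCc2ccccc2)cc1 | intermediate
25 | 5-(benzyloxy)-8-[2-(benzyloxy)-5-bromophenyl]-2-[4-(benzyloxy)phenyl]-7-(triisopropylsilyloxy)-4H-chromen-4-one | O=c1cc(-c2ccc(OCc3ccccc3)cc2)oc2c(-c3cc(Br)ccc3OCc3ccccc3)c(O[Si](C(C)C)(C(C)C)C(C)C)cc(OCc3ccccc3)c12 | intermediate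
26 | caesium 5-(benzyloxy)-8-[2-(benzyloxy)-5-bromophenyl]-2-[4-(benzyloxy)phenyl]-4-oxo-4H-chromen-7-olate | [Cs+].[O-]c1cc(OCc2ccccc2)c2c(=O)cc(-c3ccc(OCc4ccccc4)cc3)oc2c1-c1cc(Br)ccc1OCc1ccccc1 | intermediate
27 | 5,7-bis(benzyloxy)-8-[2-(benzyloxy)-5-bromophenyl]-2-[4-(benzyloxy)phenyl]-4H-chromen-4-one | O=c1cc(-c2ccc(OCc3ccccc3)cc2)oc2c(-c3cc(Br)ccc3OCc3ccccc3)c(OCc3ccccc3)cc(OCc3ccccc3)c12 | intermediate
28 | (4-(benzyloxy)-3-{5,7-bis(benzyloxy)-2-[4-(benzyloxy)phenyl]-4-oxo-4H-chromen-8-yl}phenyl)boronic acid | O=c1cc(-c2ccc(OCc3ccccc3)cc2)oc2c(-c3cc(B(O)O)ccc3OCc3ccccc3)c(OCc3ccccc3)cc(OCc3ccccc3)c12 | intermediate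
29 | 1-(2,6-dihydroxy-4-methoxyphenyl)ethan-1-one | COc1cc(O)c(C(C)=O)c(O)c1 | starting material
30 | 1-[2-(benzyloxy)-6-hydroxy-4-methoxyphenyl]ethan-1-one | COc1cc(O)c(C(C)=O)c(OCc2ccccc2)c1 | intermediate
31 | (E)-1-[2-(benzyloxy)-6-hydroxy-4-methoxyphenyl]-3-(dimethylamino)prop-2-en-1-one | COc1cc(O)c(C(=O)/C=C/N(C)C)c(OCc2ccccc2)c1 | intermediate
32 | 5-(benzyloxy)-7-methoxy-4H-chromen-4-one | COc1cc(OCc2ccccc2)c2c(=O)ccoc2c1 | intermediate
33 | (2S)-5-(benzyloxy)-2-(4-(benzyloxy)-3-{5,7-bis(benzyloxy)-2-[4-(benzyloxy)phenyl]-4-oxo-4H-chromen-8-yl}phenyl)-7-methoxy-2,3-dihydro-4H-chromen-4-one | COc1cc(OCc2ccccc2)c2c(c1)O[C@H](c1ccc(OCc3ccccc3)c(-c3c(OCc4ccccc4)cc(OCc4ccccc4)c4c(=O)cc(-c5ccc(OCc6ccccc6)cc5)oc34)c1)CC2=O | intermediate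
34 | (2S)-2-{3-[5,7-dihydroxy-2-(4-hydroxyphenyl)-4-oxo-4H-chromen-8-yl]-4-hydroxyphenyl}-5-hydroxy-7-methoxy-2,3-dihydro-4H-chromen-4-one (CNP0107492.1) | COc1cc(O)c2c(c1)O[C@H](c1ccc(O)c(-c3c(O)cc(O)c4c(=O)cc(-c5ccc(O)cc5)oc34)c1)CC2=O | target

Total step count: 15. Longest linear sequence: 11 (steps 3 to 11, then 14 and 15).

Steps most likely to fail

Step 6. The donor-substituted cyclobutenone may open too slowly. The vinylketene may oligomerise or acylate the product phenol. The ortho-substituted aryl ynol ether may be sluggish in the cycloaddition or suffer silyl migration before it reacts. The fallback gives up the annulation and forms the C8–C3' bond by Suzuki–Miyaura coupling. It sets out from 7. Selective iodine–magnesium exchange (i-PrMgCl·LiCl, THF, −40 °C) gives [2-(benzyloxy)-5-bromophenyl]magnesium chloride F1. B(OMe)3 followed by dilute acid converts this into [2-(benzyloxy)-5-bromophenyl]boronic acid F2. In parallel, commercial apigenin is perbenzylated (BnBr, K2CO3, DMF, 80 °C) to tri-O-benzylapigenin F3. F3 is iodinated at C8, the usual site for fully etherified 5,7-dioxygenated flavones (N-iodosuccinimide, catalytic CF3CO2H, CH2Cl2), to give 8-iodo-tri-O-benzylapigenin F4. Coupling of F2 with F4 (Pd(PPh3)4, K2CO3, dioxane–H2O, 80 °C) should engage the iodide of F4 ahead of the bromide of F2. It rejoins the route at 27.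

Step 14. Slow migratory insertion into the electron-rich 5,7-dioxygenated chromone would let protodeboronation and homocoupling consume the valuable boronic acid. Facial selectivity with a para-alkoxyaryl group may also be eroded. The fallback builds the flavanone ring from a chalcone and separates the enantiomers. It sets out from 27. Reductive carbonylation (Pd(OAc)2, n-butyldi(1-adamantyl)phosphine, CO/H2, TMEDA, toluene, 100 °C) gives the ring B benzaldehyde F5. Claisen–Schmidt condensation of F5 with acetophenone 30 (KOH, EtOH–THF, rt) gives the 2'-hydroxychalcone F6. NaOAc in refluxing EtOH closes F6 by oxa-Michael addition, which the 6'-alkoxy group favours, to the racemic protected flavanone F7. Preparative HPLC on a chiral stationary phase (amylose tris(3,5-dimethylphenylcarbamate)) delivers 33, where the route is rejoined. The (R)-enantiomer F8 is returned to the NaOAc equilibration.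

Step 2. Attack of the alcohol at the carbonyl carbon, with cleavage of the strained ring to acetoacetate-type esters, or acid-induced decomposition may outrun exchange at C3. The fallback forms the O–CH2Ph bond instead of the C3–O bond. It sets out from 4. Dilute aqueous HCl at rt hydrolyses the enol ether to 3-hydroxycyclobut-2-en-1-one F9, the enol of cyclobutane-1,3-dione and a strong vinylogous acid. Mitsunobu O-alkylation (BnOH, PPh3, diisopropyl azodicarboxylate, THF, 0 °C) then rejoins the route at 5.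

Further compounds
F1 | step 6 | [2-(benzyloxy)-5-bromophenyl]magnesium chloride | Cl[Mg]c1cc(Br)ccc1OCc1ccccc1
F2 | step 6 | [2-(benzyloxy)-5-bromophenyl]boronic acid | OB(O)c1cc(Br)ccc1OCc1ccccc1
F3 | step 6 | 5,7-bis(benzyloxy)-2-[4-(benzyloxy)phenyl]-4H-chromen-4-one | O=c1cc(-c2ccc(OCc3ccccc3)cc2)oc2cc(OCc3ccccc3)cc(OCc3ccccc3)c12
F4 | step 6 | 5,7-bis(benzyloxy)-2-[4-(benzyloxy)phenyl]-8-iodo-4H-chromen-4-one | O=c1cc(-c2ccc(OCc3ccccc3)cc2)oc2c(I)c(OCc3ccccc3)cc(OCc3ccccc3)c12
F5 | step 14 | 4-(benzyloxy)-3-{5,7-bis(benzyloxy)-2-[4-(benzyloxy)phenyl]-4-oxo-4H-chromen-8-yl}benzaldehyde | O=Cc1ccc(OCc2ccccc2)c(-c2c(OCc3ccccc3)cc(OCc3ccccc3)c3c(=O)cc(-c4ccc(OCc5ccccc5)cc4)oc23)c1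
F6 | step 14 | (E)-1-[2-(benzyloxy)-6-hydroxy-4-methoxyphenyl]-3-(4-(benzyloxy)-3-{5,7-bis(benzyloxy)-2-[4-(benzyloxy)phenyl]-4-oxo-4H-chromen-8-yl}phenyl)prop-2-en-1-one | COc1cc(O)c(C(=O)/C=C/c2ccc(OCc3ccccc3)c(-c3c(OCc4ccccc4)cc(OCc4ccccc4)c4c(=O)cc(-c5ccc(OCc6ccccc6)cc5)oc34)c2)c(OCc2ccccc2)c1
F7 | step 14 | racemic 5-(benzyloxy)-2-(4-(benzyloxy)-3-{5,7-bis(benzyloxy)-2-[4-(benzyloxy)phenyl]-4-oxo-4H-chromen-8-yl}phenyl)-7-methoxy-2,3-dihydro-4H-chromen-4-one | COc1cc(OCc2ccccc2)c2c(c1)OC(c1ccc(OCc3ccccc3)c(-c3c(OCc4ccccc4)cc(OCc4ccccc4)c4c(=O)cc(-c5ccc(OCc6ccccc6)cc5)oc34)c1)CC2=O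
F8 | step 14 | (2R)-enantiomer of 33 | COc1cc(OCc2ccccc2)c2c(c1)O[C@@H](c1ccc(OCc3ccccc3)c(-c3c(OCc4ccccc4)cc(OCc4ccccc4)c4c(=O)cc(-c5ccc(OCc6ccccc6)cc5)oc34)c1)CC2=O
F9 | step 2 | 3-hydroxycyclobut-2-en-1-one | O=C1C=C(O)C1
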